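The trap in this flask was the pairing of free catalyst: it runs with the square of free catalyst, so I first expected a doubled charge to repay less than a factor 2.

substrate 1.0 M; free catalyst 0.26 mol%

    2 free catalyst → spent catalyst (k1 = 0.063 L mol⁻¹ min⁻¹)
    catalyst intermediate → free catalyst + product (k2 = 0.87 min⁻¹)
    substrate + free catalyst ⇌ catalyst intermediate (K3 = 0.43 L mol⁻¹, k3 = 0.17 L mol⁻¹ min⁻¹)

* apparent order in free catalyst when 50% of the substrate are converted (percent change of the rate of making product for one percent more free catalyst charged)
* factor on the rate of making product when 50% of the substrate are converted if free catalyst is charged twice over

I wrote a for the share of substrate left and c for the share of free catalyst left. The intermediate is used up at 52 h⁻¹ or more, far faster than free catalyst pairs off at the start, at 0.0197 h⁻¹. I therefore held it steady (the steady-state approximation), which gave an effective turnover constant 0.117 L mol⁻¹ min⁻¹, and I neglected the 11.8% of the working catalyst (free catalyst plus intermediate) that it holds with substrate as charged.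

Then a falls as this constant times the catalyst charge times a times c, while c falls as twice 0.063 L mol⁻¹ min⁻¹ times that charge times c squared. Dividing these, the charge cancels and c = a^n, where the loss ratio n, twice the pairing constant over the turnover constant, is 1.08.

I turned the settings one at a time, at 50% conversion. With more catalyst charged, c stays at 47.4% and the rate follows the charge, so I expected order 1 and factor 2. A constant that raises the turnover constant also lowers n, which leaves more c, so its effect on the rate is multiplied by 1.75. That gave 0.546 for the product step and 1.20 for the binding step.

The forecast gave order 1 and factor 2, since “the fraction of catalyst lost by 50 % conversion does not depend on the charge”. The run gave factor 2.00 and these percent changes of the rate: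

| one percent more on | by hand | run |
|---|---|---|
| free catalyst charged | 1 | 1.0 |
| product step constant | 0.546 | 0.53 |
| binding step constants | 1.20 | 1.2 |

At 40.0 h this flask's free catalyst bound substrate 550 times as fast as it paired off (forward rate alone), and with 0.45 falling back per intermediate going on, as read at 15.3 h, that is about 381 product per free catalyst lost, close to the 410 by which substrate then stood above free catalyst. With n, the 12.6% of substrate left at 400 h gives 89.3% spent catalyst, and the flask held 87.9%.

Its constants come from no measurement; no experiment stands behind them.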